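**Retrosynthetic overview**

1. The target is reached from 3,5,7-trimethoxy-2-[3,4,5-tris(benzyloxy)phenyl]chromen-4-one 16 by chelation-controlled 5-O-demethylation, Elbs hydroxylation at C8 (para to the freed 5-OH) and hydrogenolysis of the ring B benzyl ethers.
2. The strategy rests on one feature: the bonds O1–C8a and C4–C4a sit on neighbouring carbons of ring A, so an aryne spanning C4a≡C8a can take the pyranone oxygen and the C4 acyl carbon from a single carboxyl group.
3. 16 is disconnected into the ortho-silylaryl triflate 7 (source of 3,5-dimethoxybenzyne) and the β-methoxyacrylic acid 13; the β-methoxyl is the leaving group for the O1–C2 closure. Ring C is the only ring formed; rings A and B are bought.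
4. 7 comes from 3,5-dimethoxyphenol by carbamate-directed ortho-silylation and triflation; 13 comes from tribenzylgallic acid and methyl methoxyacetate by enolate acylation, enol O-methylation and saponification.
5. Both ring A ether oxygens travel as methyl ethers, so the two positions ortho to the directing carbamate are equivalent and the silane can only enter at the future C4a. A benzyl/methyl pair would leave that lithiation ambiguous; the C5 and C7 oxygens are told apart later by the C4 carbonyl.

Key step: step 8

Remark on the chemistry: the enol ether in 12, 13 and 15 is drawn and named as the Z isomer for definiteness. Its geometry is lost in the enolate of the addition–elimination, so the E isomer or a mixture should serve equally.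

**Route**

Step 1
Reactants: 1 3,5-dimethoxyphenol
Product: 2 3,5-dimethoxyphenyl N-isopropylcarbamate
Conditions: i-PrNCO, Et3N (cat.), CH2Cl2, rt
Reagents that add atoms: isopropyl isocyanate, CC(C)N=C=O
Why: Base-catalysed addition of the phenol to the isocyanate (carbamoylation) installs an N-monoalkyl carbamate that directs ortho-lithiation strongly and can later be removed under mild, non-acidic conditions.

Step 2
Reactants: 2 3,5-dimethoxyphenyl N-isopropylcarbamate
Product: 5 3,5-dimethoxy-2-(trimethylsilyl)phenyl N-isopropylcarbamate, via N-silyl carbamate 3 (not isolated), via N-silyl ortho-silyl carbamate 4 (not isolated)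
Conditions: TBSOTf, TMEDA, Et2O, 0 °C to rt; n-BuLi, TMEDA, −78 °C; Me3SiCl, −78 °C to rt; aq NaHSO4
Reagents that add atoms: chlorotrimethylsilane, C[Si](C)(C)Cl
Why: After in-situ N-silylation the O-aryl carbamate directs lithiation to its ortho position (directed ortho-metalation); the two ortho sites are equivalent, so one regioisomer is expected, the aryllithium is silylated at −78 °C before an anionic ortho-Fries shift can set in, and the N–Si bond is hydrolysed on acidic work-up.

Step 3
Reactants: 5 3,5-dimethoxy-2-(trimethylsilyl)phenyl N-isopropylcarbamate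
Product: 7 3,5-dimethoxy-2-(trimethylsilyl)phenyl trifluoromethanesulfonate, via silylphenol 6 (not isolated)
Conditions: DBU, Et2NH, MeCN, 40 °C; then PhNTf2, rt
Reagents that add atoms: N-phenylbis(trifluoromethanesulfonimide), O=S(=O)(N(c1ccccc1)S(=O)(=O)C(F)(F)F)C(F)(F)F
Why: DBU removes the carbamate N–H and triggers E1cB loss of isopropyl isocyanate (scavenged by Et2NH as a urea), and the phenoxide set free is O-triflated in the same flask, which avoids acid and hence protodesilylation of the electron-rich arylsilane.

Step 4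
Reactants: 8 3,4,5-tris(benzyloxy)benzoic acid
Product: 9 3,4,5-tris(benzyloxy)benzoyl chloride
Conditions: (COCl)2, DMF (cat.), CH2Cl2, 0 °C to rt; concentrate, use crude
Reagents that add atoms: oxalyl chloride, ClC(=O)C(=O)Cl
Why: Acid chloride formation through the chloroiminium (Vilsmeier-type) species is routine and leaves aryl benzyl ethers untouched.

Step 5
Reactants: 9 3,4,5-tris(benzyloxy)benzoyl chloride; 10 methyl methoxyacetate
Product: 11 methyl 2-methoxy-3-oxo-3-[3,4,5-tris(benzyloxy)phenyl]propanoate (racemic)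
Conditions: 10 (2.2 equiv), LiN(SiMe3)2 (2.3 equiv), THF, −78 °C; then 9, −78 to 0 °C; aq NH4Cl
Reagents that add atoms: none
Why: C-Acylation of the preformed lithium ester enolate by the acid chloride (crossed Claisen-type condensation) should give the β-keto ester, the second equivalent of enolate deprotonating the product so that it is not acylated again; the new C2 stereocentre forms as a racemate and is erased in step 6.

Step 6
Reactants: 11 methyl 2-methoxy-3-oxo-3-[3,4,5-tris(benzyloxy)phenyl]propanoate
Product: 12 methyl (Z)-2,3-dimethoxy-3-[3,4,5-tris(benzyloxy)phenyl]prop-2-enoate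
Conditions: Cs2CO3, Me2SO4, DMF, 0 °C to rt
Reagents that add atoms: dimethyl sulfate, COS(=O)(=O)OC
Why: O-Alkylation of the ambident β-keto ester enolate is favoured by the loosely paired caesium enolate in DMF, the hard sulfate electrophile and the fully substituted, alkoxy-bearing α-carbon, and should give the enol ether as a mixture of geometric isomers that are both usable.

Step 7
Reactants: 12 methyl (Z)-2,3-dimethoxy-3-[3,4,5-tris(benzyloxy)phenyl]prop-2-enoate
Product: 13 (Z)-2,3-dimethoxy-3-[3,4,5-tris(benzyloxy)phenyl]prop-2-enoic acid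
Conditions: LiOH·H2O, THF/MeOH/H2O, 60 °C; then 1 M HCl to pH 3–4, 0 °C; use promptly
Reagents that add atoms: lithium hydroxide, [Li+].[OH-]
Why: Saponification by acyl–oxygen cleavage should give the acid, since the enol ether is a vinylogous carbonate that resists hydroxide and a brief cold dilute acid quench.

Step 8
Reactants: 7 3,5-dimethoxy-2-(trimethylsilyl)phenyl trifluoromethanesulfonate; 13 (Z)-2,3-dimethoxy-3-[3,4,5-tris(benzyloxy)phenyl]prop-2-enoic acid
Product: 16 3,5,7-trimethoxy-2-[3,4,5-tris(benzyloxy)phenyl]-4H-chromen-4-one, via 3,5-dimethoxybenzyne 14 (not isolated), via ortho-hydroxyaryl enone 15 (not isolated)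
Conditions: 7 (1.5 equiv), CsF (4 equiv), THF, 125 °C, sealed tube; dilute HCl work-up
Reagents that add atoms: none
Why: Proposed new method: fluoride attacks silicon in 7 and expels triflate to give aryne 14; the caesium carboxylate of 13 adds through oxygen to the aryne carbon remote from the flanking methoxyl (future C8a), and the aryl anion left at C4a attacks the ester carbonyl through a four-membered alkoxide that opens to the ortho-acylphenoxide of 15, a formal insertion of the aryne into the carboxyl C–O bond. The phenoxide then adds to the β-carbon of the enone and the resulting enolate expels methoxide, so ring C closes by a 6-endo-trig oxa-Michael addition–elimination with the C3 methoxyl already in place, and O1–C8a, C4–C4a and O1–C2 are made in one flask. The closest known reaction is the CsF-mediated insertion of arynes into carboxylic acid C–O bonds, which gives ortho-hydroxyaryl ketones, 4-chromanones from acrylic acids and flavones from arylpropiolic acids; what is new is the termination by displacement of a β-alkoxy group on a tetrasubstituted acrylic acid. The step needs regioselective attack on the unsymmetrical aryne, and the methoxyl next to the triple bond secures it by making the distal carbon the electrophilic one and stabilising the adjacent developing anion inductively, which outweighs the weak opposite bias of the remote methoxyl. No stereocentre is formed, both alkene isomers converge on 16, and quenching of the aryl anion to the simple aryl ester is disfavoured by the aprotic medium and the high temperature.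

Step 9
Reactants: 16 3,5,7-trimethoxy-2-[3,4,5-tris(benzyloxy)phenyl]-4H-chromen-4-one
Product: 17 5-hydroxy-3,7-dimethoxy-2-[3,4,5-tris(benzyloxy)phenyl]-4H-chromen-4-one
Conditions: AlCl3 (5 equiv), MeCN, rt to 50 °C; then 2 M HCl
Reagents that add atoms: none
Why: Chelation-controlled ether cleavage: AlCl3 binds the C4 carbonyl and the peri 5-methoxyl oxygen in a six-membered chelate so that chloride removes only that methyl group (SN2), while the 3- and 7-methoxyls and the non-chelated benzyl ethers should be spared by the nitrile-moderated Lewis acid.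

Step 10
Reactants: 17 5-hydroxy-3,7-dimethoxy-2-[3,4,5-tris(benzyloxy)phenyl]-4H-chromen-4-one
Product: 19 5,8-dihydroxy-3,7-dimethoxy-2-[3,4,5-tris(benzyloxy)phenyl]-4H-chromen-4-one, via potassium 8-sulfate 18 (not isolated)
Conditions: K2S2O8, aq KOH, pyridine, 0 °C to rt; then aq HCl, Na2SO3, dioxane, 80 °C
Reagents that add atoms: potassium peroxodisulfate, [K+].[K+].[O-]S(=O)(=O)OOS(=O)(=O)[O-]
Why: Elbs persulfate oxidation: the 5-phenoxide attacks a peroxide oxygen of peroxodisulfate through its para carbon C8 to give aryl sulfate 18, which is shielded from over-oxidation and is hydrolysed by hot dilute acid to the quinol, unreacted 17 being recoverable for another pass.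

Step 11
Reactants: 19 5,8-dihydroxy-3,7-dimethoxy-2-[3,4,5-tris(benzyloxy)phenyl]-4H-chromen-4-one
Product: 20 5,8,3',4',5'-pentahydroxy-3,7-dimethoxyflavone
Conditions: H2 (1 atm), Pd/C, THF/MeOH, rt; filter and concentrate under argon
Reagents that add atoms: none
Why: Hydrogenolysis over Pd/C cleaves the three benzyl aryl ethers while the methyl ethers and the chromone core are inert, and the air-sensitive polyphenol is handled under inert gas.

**Compound list**

1 | 3,5-dimethoxyphenol | COc1cc(O)cc(OC)c1 | starting material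
2 | 3,5-dimethoxyphenyl N-isopropylcarbamate | CC(C)NC(=O)Oc1cc(OC)cc(OC)c1 | intermediate
3 | 3,5-dimethoxyphenyl N-(tert-butyldimethylsilyl)-N-isopropylcarbamate | CC(C)N(C(=O)Oc1cc(OC)cc(OC)c1)[Si](C)(C)C(C)(C)C | intermediate (not isolated)
4 | 3,5-dimethoxy-2-(trimethylsilyl)phenyl N-(tert-butyldimethylsilyl)-N-isopropylcarbamate | CC(C)N(C(=O)Oc1cc(OC)cc(OC)c1[Si](C)(C)C)[Si](C)(C)C(C)(C)C | intermediate (not isolated)
5 | 3,5-dimethoxy-2-(trimethylsilyl)phenyl N-isopropylcarbamate | CC(C)NC(=O)Oc1cc(OC)cc(OC)c1[Si](C)(C)C | intermediate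
6 | 3,5-dimethoxy-2-(trimethylsilyl)phenol | COc1cc(O)c([Si](C)(C)C)c(OC)c1 | intermediate (not isolated)
7 | 3,5-dimethoxy-2-(trimethylsilyl)phenyl trifluoromethanesulfonate | COc1cc(OC)c([Si](C)(C)C)c(OS(=O)(=O)C(F)(F)F)c1 | intermediate
8 | 3,4,5-tris(benzyloxy)benzoic acid | OC(=O)c1cc(OCc2ccccc2)c(OCc2ccccc2)c(OCc2ccccc2)c1 | starting material
9 | 3,4,5-tris(benzyloxy)benzoyl chloride | ClC(=O)c1cc(OCc2ccccc2)c(OCc2ccccc2)c(OCc2ccccc2)c1 | intermediate
10 | methyl methoxyacetate | COCC(=O)OC | starting material
11 | methyl 2-methoxy-3-oxo-3-[3,4,5-tris(benzyloxy)phenyl]propanoate (racemic) | COC(=O)C(OC)C(=O)c1cc(OCc2ccccc2)c(OCc2ccccc2)c(OCc2ccccc2)c1 | intermediate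
12 | methyl (Z)-2,3-dimethoxy-3-[3,4,5-tris(benzyloxy)phenyl]prop-2-enoate | CO/C(c1cc(OCc2ccccc2)c(OCc2ccccc2)c(OCc2ccccc2)c1)=C(\OC)C(=O)OC | intermediate
13 | (Z)-2,3-dimethoxy-3-[3,4,5-tris(benzyloxy)phenyl]prop-2-enoic acid | CO/C(c1cc(OCc2ccccc2)c(OCc2ccccc2)c(OCc2ccccc2)c1)=C(\OC)C(=O)O | intermediate
14 | 3,5-dimethoxybenzyne (1,2-didehydro-3,5-dimethoxybenzene) | COC1=CC#CC(OC)=C1 | intermediate (not isolated)
15 | (Z)-1-(2-hydroxy-4,6-dimethoxyphenyl)-2,3-dimethoxy-3-[3,4,5-tris(benzyloxy)phenyl]prop-2-en-1-one | CO/C(c1cc(OCc2ccccc2)c(OCc2ccccc2)c(OCc2ccccc2)c1)=C(\OC)C(=O)c1c(O)cc(OC)cc1OC | intermediate (not isolated)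
16 | 3,5,7-trimethoxy-2-[3,4,5-tris(benzyloxy)phenyl]-4H-chromen-4-one | COc1cc(OC)c2c(=O)c(OC)c(-c3cc(OCc4ccccc4)c(OCc4ccccc4)c(OCc4ccccc4)c3)oc2c1 | intermediate
17 | 5-hydroxy-3,7-dimethoxy-2-[3,4,5-tris(benzyloxy)phenyl]-4H-chromen-4-one | COc1cc(O)c2c(=O)c(OC)c(-c3cc(OCc4ccccc4)c(OCc4ccccc4)c(OCc4ccccc4)c3)oc2c1 | intermediate
18 | potassium 5-hydroxy-3,7-dimethoxy-4-oxo-2-[3,4,5-tris(benzyloxy)phenyl]-4H-chromen-8-yl sulfate | COc1cc(O)c2c(=O)c(OC)c(-c3cc(OCc4ccccc4)c(OCc4ccccc4)c(OCc4ccccc4)c3)oc2c1OS(=O)(=O)[O-].[K+] | intermediate (not isolated)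
19 | 5,8-dihydroxy-3,7-dimethoxy-2-[3,4,5-tris(benzyloxy)phenyl]-4H-chromen-4-one | COc1cc(O)c2c(=O)c(OC)c(-c3cc(OCc4ccccc4)c(OCc4ccccc4)c(OCc4ccccc4)c3)oc2c1O | intermediate
20 | 5,8,3',4',5'-pentahydroxy-3,7-dimethoxyflavone (5,8-dihydroxy-3,7-dimethoxy-2-(3,4,5-trihydroxyphenyl)-4H-chromen-4-one) | COc1cc(O)c2c(=O)c(OC)c(-c3cc(O)c(O)c(O)c3)oc2c1O | target

**Step count**

Total: 11 steps. Longest linear sequence: 8 steps (steps 4 to 11, from 8).

**Steps most likely to fail**

Step 8 (carries the label). The aryl anion may be protonated before the acyl shift, which would end at the simple aryl ester. The sequence may also stop at the ring-open enone if addition–elimination at the crowded, donor-substituted β-carbon is slow, or the aryne may be captured by the enol ether in a [2+2] reaction. If only the ring closure stalls, brief treatment of crude 15 with TsOH in warm toluene should finish it. The full fallback uses known reactions only and sets out from 7 and 9. The established CsF-mediated insertion of the same aryne into the C–O bond of methoxyacetic acid (THF, 125 °C) should give 1-(2-hydroxy-4,6-dimethoxyphenyl)-2-methoxyethan-1-one F1. O-Acylation of F1 with 9 (pyridine, DMAP) should give 3,5-dimethoxy-2-(2-methoxyacetyl)phenyl 3,4,5-tris(benzyloxy)benzoate F2. Baker–Venkataraman rearrangement (KOH, pyridine, 50 °C) should give 1-(2-hydroxy-4,6-dimethoxyphenyl)-2-methoxy-3-[3,4,5-tris(benzyloxy)phenyl]propane-1,3-dione F3. Acid-catalysed cyclodehydration (TsOH, toluene, 80 °C) closes ring C and comes back to the route at 16.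

Step 10. The lipophilic, chelated phenoxide may dissolve poorly and convert slowly, and competing attack at C6 or oxidative degradation may erode the material. The fallback sets out from 16 and avoids persulfate. Electrophilic iodination (N-iodosuccinimide, cat. CF3CO2H, MeCN) at C8, the site normally taken by electrophiles in 5,7-dialkoxyflavones, should give 8-iodo-3,5,7-trimethoxy-2-[3,4,5-tris(benzyloxy)phenyl]-4H-chromen-4-one F4. Miyaura borylation (B2pin2, PdCl2(dppf), KOAc, dioxane, 80 °C) should give the 8-pinacolboronate 3,5,7-trimethoxy-8-(4,4,5,5-tetramethyl-1,3,2-dioxaborolan-2-yl)-2-[3,4,5-tris(benzyloxy)phenyl]-4H-chromen-4-one F5. Oxidation (NaBO3·4H2O, THF/H2O, rt) should give 8-hydroxy-3,5,7-trimethoxy-2-[3,4,5-tris(benzyloxy)phenyl]-4H-chromen-4-one F6. Chelation-controlled 5-O-demethylation under the conditions of step 9 (AlCl3, MeCN) then comes back to the route at 19, with steps 9 and 10 bypassed.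

Step 6. The ambident enolate may be methylated at the α-carbon instead of oxygen, which gives a quaternary ester that cannot form the enol ether. The fallback sets out from 11 and never passes through an enolate. Acid-catalysed ketalisation (HC(OMe)3, MeOH, cat. TsOH, 50 °C) should give the dimethyl ketal methyl 2,3,3-trimethoxy-3-[3,4,5-tris(benzyloxy)phenyl]propanoate F7. Elimination of methanol from the ketal (Me3SiOTf, i-Pr2NEt, CH2Cl2, 0 °C to rt) comes back to the route at 12.

**Further compounds**

F1 | step 8 | 1-(2-hydroxy-4,6-dimethoxyphenyl)-2-methoxyethan-1-one | COCC(=O)c1c(O)cc(OC)cc1OC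
F2 | step 8 | 3,5-dimethoxy-2-(2-methoxyacetyl)phenyl 3,4,5-tris(benzyloxy)benzoate | COCC(=O)c1c(OC)cc(OC)cc1OC(=O)c1cc(OCc2ccccc2)c(OCc2ccccc2)c(OCc2ccccc2)c1
F3 | step 8 | 1-(2-hydroxy-4,6-dimethoxyphenyl)-2-methoxy-3-[3,4,5-tris(benzyloxy)phenyl]propane-1,3-dione | COC(C(=O)c1c(O)cc(OC)cc1OC)C(=O)c1cc(OCc2ccccc2)c(OCc2ccccc2)c(OCc2ccccc2)c1
F4 | step 10 | 8-iodo-3,5,7-trimethoxy-2-[3,4,5-tris(benzyloxy)phenyl]-4H-chromen-4-one | COc1cc(OC)c2c(=O)c(OC)c(-c3cc(OCc4ccccc4)c(OCc4ccccc4)c(OCc4ccccc4)c3)oc2c1I
F5 | step 10 | 3,5,7-trimethoxy-8-(4,4,5,5-tetramethyl-1,3,2-dioxaborolan-2-yl)-2-[3,4,5-tris(benzyloxy)phenyl]-4H-chromen-4-one | COc1cc(OC)c2c(=O)c(OC)c(-c3cc(OCc4ccccc4)c(OCc4ccccc4)c(OCc4ccccc4)c3)oc2c1B1OC(C)(C)C(C)(C)O1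
F6 | step 10 | 8-hydroxy-3,5,7-trimethoxy-2-[3,4,5-tris(benzyloxy)phenyl]-4H-chromen-4-one | COc1cc(OC)c2c(=O)c(OC)c(-c3cc(OCc4ccccc4)c(OCc4ccccc4)c(OCc4ccccc4)c3)oc2c1O
F7 | step 6 | methyl 2,3,3-trimethoxy-3-[3,4,5-tris(benzyloxy)phenyl]propanoate | COC(=O)C(OC)C(OC)(OC)c1cc(OCc2ccccc2)c(OCc2ccccc2)c(OCc2ccccc2)c1
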